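| flask | substrate | partner | free catalyst | remark |
|---|---|---|---|---|
| east | 0.050 M | 0.028 M | 65 µM | run made earlier |
| north | 0.050 M | 0.11 M | 65 µM | run made earlier |
| south-east | 0.050 M | 0.055 M | 32 µM | run made earlier |
| flask | 0.050 M | 0.0550 M | 65 µM |  |

- east (time / min: product / %, substrate / %): 6.00: 2, 100; 15.0: 9, 98; 20.0: 4, 98; 30.0: 9, 91; 40.0: 10, 91; 50.0: 10, 87
- north (time / min: product / %, substrate / %): 2.50: 0, 97; 8.00: 0, 96; 15.0: 6, 91; 20.0: 8, 92; 30.0: 13, 91; 40.0: 14, 87; 50.0: 20, 83
- south-east (time / min: product / %, substrate / %): 4.00: 0, 97; 8.00: 0, 103; 15.0: 3, 94; 25.0: 4, 95; 50.0: 8, 92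

(each reading ± 2 percentage points)

1. apparent order in partner when 30% of the substrate are converted (percent change of the rate of making product for one percent more partner charged)

- the earlier runs were read with a standard deviation of 2 percentage points

Take the east and north runs, which share substrate and free catalyst and differ in partner charge by a factor of 3.93. At 50.0 min I average product and substrate lost, as fractions of the substrate charged: east reads 11.5% and north 18.5%, each from readings with a scatter of 2 points.

Now turn the question round. For a rate proportional to partner, north needs 45.2%. For a rate indifferent to partner, north needs the east value. These are the two ends, with slopes of one and zero on a log-log plot, as on a Bode plot. North stands between them, and the ratio of the two means is 1.61.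

Joining the ends gives my charge exponent, the logarithm of the conversion ratio over the logarithm of the partner ratio, 0.347, a reading of the apparent order. The flask sits midway on that logarithmic scale, a factor of 1.96 above east and 2.00 below north. These readings stop short of 30% conversion, but I commit to 0.347 for the flask.

The forecast says 0.55, which is higher than my value. It argues from “partial saturation in partner”.

The flask gives 0.43, below the forecast and above my exponent.

    catalyst intermediate A ⇌ catalyst intermediate B (K = 1.80, k = 0.560 s⁻¹)
    partner + free catalyst ⇌ catalyst intermediate A (K = 8.90 M⁻¹, k = 10.0 M⁻¹ s⁻¹)
    catalyst intermediate C → catalyst intermediate D (k = 0.400 s⁻¹)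
    2 catalyst intermediate C ⇌ resting dimer, settled at all times (K = 2.70 × 10⁵ M⁻¹)
    substrate + catalyst intermediate B → catalyst intermediate C (k = 11.0 M⁻¹ s⁻¹)
    catalyst intermediate D → free catalyst + product (k = 0.450 s⁻¹)

In the flask, the equilibrium constant for partner binding free catalyst, times partner as charged, is 0.49. Carried from east to the flask, my exponent 0.347 raises the east mean by a factor of 1.26 to 14.5% at 50.0 min. Scaled in proportion to time, that is 11.6% at 40.0 min, when the flask holds 11.9% product.

All runs were generated by integration from invented constants.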